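## Retrosynthetic overview
1. The C2–SMe bond is cut last. It is formed by electrophilic sulfenylation of 4,5,6-tribromo-3-(methylsulfanyl)-1H-indole with MeSCl.
2. The N1–C2 bond is cut next. The pyrrole ring closes by acid condensation of an aniline NH2 onto a masked aldehyde held ortho to it.
3. The C3–C3a bond and the C3–SMe group arrive together, through a Gassman azasulfonium ylide [2,3]-shift between 3,4,5-tribromoaniline and MeSCH2CH(OMe)2.
4. All three bromines are bought with the aniline. Its two ortho positions are equivalent, so only the 4,5,6-isomer can form, and no step uses a metal or base that attacks C–Br.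
5. Ring order: the benzene ring is purchased, and the pyrrole ring is the only ring formed (step 2).

Assumption: the target has no stereocentre and its SMILES carries no stereo descriptor, so "single enantiomer" requires no stereocontrol. Compounds 1 and 2 are taken as catalogue chemicals.

## Route

Step 1
Reactants: 1 3,4,5-tribromoaniline; 2 (methylsulfanyl)acetaldehyde dimethyl acetal (1,1-dimethoxy-2-(methylsulfanyl)ethane)
Product: 6 (±)-3,4,5-tribromo-2-[2,2-dimethoxy-1-(methylsulfanyl)ethyl]aniline, via N-chloro-3,4,5-tribromoaniline 3 (not isolated), via (2,2-dimethoxyethyl)(methyl)(3,4,5-tribromoanilino)sulfonium chloride 4 (not isolated), via 2,2-dimethoxy-1-[methyl(3,4,5-tribromoanilino)sulfonio]ethan-1-ide 5 (not isolated)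
Conditions: t-BuOCl, CH2Cl2/MeCN, −60 °C; then 2, −60 °C; then Et3N, −60 °C → reflux
Reagents that add atoms: tert-butyl hypochlorite, CC(C)(C)OCl (its Cl is carried only by 3 and 4; all heavy atoms of 6 come from 1 and 2)
Why: This is the first stage of the Gassman indole synthesis, in which N-chlorination, S-attack on N–Cl, ylide formation at the acetal-acidified S–CH2 and a Sommelet–Hauser [2,3]-sigmatropic shift with re-aromatisation place the CH(SMe)CH(OMe)2 carbon on one of the two equivalent ortho positions, and the new CH(SMe) centre is racemic and is erased in step 2.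

Step 2
Reactants: 6 (±)-3,4,5-tribromo-2-[2,2-dimethoxy-1-(methylsulfanyl)ethyl]aniline
Product: 8 4,5,6-tribromo-3-(methylsulfanyl)-1H-indole, via 2-(2-amino-4,5,6-tribromophenyl)-2-(methylsulfanyl)acetaldehyde 7 (not isolated)
Conditions: 2 M aq HCl, Et2O/THF, rt
Reagents that add atoms: water, O (supplies the carbonyl O of 7 only; all heavy atoms of 8 come from 6)
Why: This is the closing stage of the Gassman indole synthesis, in which acetal hydrolysis unmasks aldehyde 7, the ortho NH2 adds to it and dehydration follows, with aromatisation driving the cyclocondensation despite the weakly nucleophilic nitrogen and removing the racemic centre.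

Step 3
Reactants: 8 4,5,6-tribromo-3-(methylsulfanyl)-1H-indole
Product: 10 4,5,6-tribromo-2,3-bis(methylsulfanyl)-1H-indole, via 4,5,6-tribromo-3,3-bis(methylsulfanyl)-3H-indol-1-ium chloride 9 (not isolated)
Conditions: MeSSMe (0.55 equiv), SO2Cl2 (0.55 equiv), CH2Cl2, −20 → 0 °C; then 8, CH2Cl2, 0 °C → rt
Reagents that add atoms: methanesulfenyl chloride, CSCl, made in the flask from dimethyl disulfide, CSSC, and sulfuryl chloride, O=S(=O)(Cl)Cl
Why: This is an electrophilic aromatic sulfenylation (the second sulfenylation of an indole), in which MeSCl attacks C3 ipso to give indoleninium 9, a 1,2-sulfur shift to C2 and loss of HCl restore the indole, and direct C2 attack would give the same product because both sulfur groups are SMe, while the C–Br bonds are inert.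

## Compound list
1 | 3,4,5-tribromoaniline | Nc1cc(Br)c(Br)c(Br)c1 | starting material
2 | (methylsulfanyl)acetaldehyde dimethyl acetal | COC(OC)CSC | starting material
3 | N-chloro-3,4,5-tribromoaniline | ClNc1cc(Br)c(Br)c(Br)c1 | intermediate (not isolated)
4 | (2,2-dimethoxyethyl)(methyl)(3,4,5-tribromoanilino)sulfonium chloride | C[S+](CC(OC)OC)Nc1cc(Br)c(Br)c(Br)c1.[Cl-] | intermediate (not isolated)
5 | 2,2-dimethoxy-1-[methyl(3,4,5-tribromoanilino)sulfonio]ethan-1-ide (S–CH ylide of 4) | C[S+]([CH-]C(OC)OC)Nc1cc(Br)c(Br)c(Br)c1 | intermediate (not isolated)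
6 | (±)-3,4,5-tribromo-2-[2,2-dimethoxy-1-(methylsulfanyl)ethyl]aniline | COC(OC)C(SC)c1c(N)cc(Br)c(Br)c1Br | intermediate
7 | 2-(2-amino-4,5,6-tribromophenyl)-2-(methylsulfanyl)acetaldehyde (racemic) | O=CC(SC)c1c(N)cc(Br)c(Br)c1Br | intermediate (not isolated)
8 | 4,5,6-tribromo-3-(methylsulfanyl)-1H-indole | CSc1c[nH]c2cc(Br)c(Br)c(Br)c12 | intermediate
9 | 4,5,6-tribromo-3,3-bis(methylsulfanyl)-3H-indol-1-ium chloride | CSC1(SC)C=[NH+]c2cc(Br)c(Br)c(Br)c12.[Cl-] | intermediate (not isolated)
10 | 4,5,6-tribromo-2,3-bis(methylsulfanyl)-1H-indole | CSc1[nH]c2cc(Br)c(Br)c(Br)c2c1SC | target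

## Totals
Total step count: 3
Longest linear sequence: 3

## The three steps most likely to fail, most risky first

**Step 1.**
- Risk: The ylide is not carbonyl-stabilised. Deprotonation at S–CH3 or at N–H can therefore compete with deprotonation at S–CH2, methoxide may be lost by β-elimination, and the shift must end next to a bromine.
- Fallback: This route drops sulfonium chemistry and builds the pyrrole ring from an alkyne. It sets out from 1 and comes back at 8.
- Ortho-iodination of 1 (NIS, cat. TFA, MeCN) gives 3,4,5-tribromo-2-iodoaniline F1.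
- A C–I-selective Sonogashira coupling with trimethylsilylacetylene (PdCl2(PPh3)2, CuI, Et3N, rt) gives 3,4,5-tribromo-2-[(trimethylsilyl)ethynyl]aniline F2.
- K2CO3 (cat.) in MeOH gives 3,4,5-tribromo-2-ethynylaniline F3.
- CuI-catalysed 5-endo-dig cycloisomerisation (DMF, 100 °C) gives 4,5,6-tribromo-1H-indole F4.
- One equivalent of MeSCl (CH2Cl2, 0 °C) sulfenylates C3 of F4 and delivers 8.

**Step 3.**
- Risk: The tribromoindole is electron-poor and C3 is crowded by the 4-Br, so the second sulfenylation may be slow. The HCl set free may also scramble or cleave the sulfide groups.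
- Fallback: This route replaces electrophilic substitution by directed C2 metalation. It sets out from 8 and comes back at 10.
- Boc2O with DMAP (MeCN) gives tert-butyl 4,5,6-tribromo-3-(methylsulfanyl)-1H-indole-1-carboxylate F5.
- TMPMgCl·LiCl (THF, −20 °C) deprotonates C2 without Br/Mg exchange. It gives tert-butyl 4,5,6-tribromo-2-(chloromagnesio)-3-(methylsulfanyl)-1H-indole-1-carboxylate F6.
- S-methyl methanethiosulfonate traps F6 to give tert-butyl 4,5,6-tribromo-2,3-bis(methylsulfanyl)-1H-indole-1-carboxylate F7.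
- Non-acidic methanolysis of F7 (cat. NaOMe, MeOH/THF, rt) gives 10.

**Step 2.**
- Risk: The tribromoaniline nitrogen is a poor nucleophile, and the α-thio aldehyde 7 may lose MeSH or self-condense before it cyclises.
- Fallback: This route closes the ring by lactamisation and installs the C2 sulfur nucleophilically. It sets out from 1, which is chlorinated to 3 exactly as in step 1, and comes back at 10.
- Compound 3 is trapped with ethyl (methylsulfanyl)acetate instead of 2. This gives (2-ethoxy-2-oxoethyl)(methyl)(3,4,5-tribromoanilino)sulfonium chloride F8.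
- Et3N triggers the Sommelet–Hauser shift, now ester-stabilised and regiochemically unambiguous. It gives ethyl 2-(2-amino-4,5,6-tribromophenyl)-2-(methylsulfanyl)acetate F9.
- 2 M HCl closes F9 to 4,5,6-tribromo-3-(methylsulfanyl)-1,3-dihydro-2H-indol-2-one F10.
- Lawesson's reagent (toluene, 90 °C) gives 4,5,6-tribromo-3-(methylsulfanyl)-1,3-dihydro-2H-indole-2-thione F11.
- MeI with K2CO3 (acetone, rt) alkylates the soft sulfur of F11 and aromatises to 10.

## Further compounds
F1 | step 1 | 3,4,5-tribromo-2-iodoaniline | Nc1cc(Br)c(Br)c(Br)c1I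
F2 | step 1 | 3,4,5-tribromo-2-[(trimethylsilyl)ethynyl]aniline | C[Si](C)(C)C#Cc1c(N)cc(Br)c(Br)c1Br
F3 | step 1 | 3,4,5-tribromo-2-ethynylaniline | C#Cc1c(N)cc(Br)c(Br)c1Br
F4 | step 1 | 4,5,6-tribromo-1H-indole | Brc1cc2[nH]ccc2c(Br)c1Br
F5 | step 3 | tert-butyl 4,5,6-tribromo-3-(methylsulfanyl)-1H-indole-1-carboxylate | CSc1cn(C(=O)OC(C)(C)C)c2cc(Br)c(Br)c(Br)c12
F6 | step 3 | tert-butyl 4,5,6-tribromo-2-(chloromagnesio)-3-(methylsulfanyl)-1H-indole-1-carboxylate | CSc1c([Mg]Cl)n(C(=O)OC(C)(C)C)c2cc(Br)c(Br)c(Br)c12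
F7 | step 3 | tert-butyl 4,5,6-tribromo-2,3-bis(methylsulfanyl)-1H-indole-1-carboxylate | CSc1c(SC)c2c(Br)c(Br)c(Br)cc2n1C(=O)OC(C)(C)C
F8 | step 2 | (2-ethoxy-2-oxoethyl)(methyl)(3,4,5-tribromoanilino)sulfonium chloride | CCOC(=O)C[S+](C)Nc1cc(Br)c(Br)c(Br)c1.[Cl-]
F9 | step 2 | ethyl 2-(2-amino-4,5,6-tribromophenyl)-2-(methylsulfanyl)acetate (racemic) | CCOC(=O)C(SC)c1c(N)cc(Br)c(Br)c1Br
F10 | step 2 | 4,5,6-tribromo-3-(methylsulfanyl)-1,3-dihydro-2H-indol-2-one (racemic) | CSC1C(=O)Nc2cc(Br)c(Br)c(Br)c12
F11 | step 2 | 4,5,6-tribromo-3-(methylsulfanyl)-1,3-dihydro-2H-indole-2-thione (racemic) | CSC1C(=S)Nc2cc(Br)c(Br)c(Br)c12
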